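(The runs are calculated from invented constants; scatter was added.)

A small charge of reagent dropped into the flask goes partly to starting material and partly to mono adduct, so I divided those two rates, and reagent and time fell out. The mono adduct lost per unit of charge taking its first reagent is then the ratio of mono adduct to starting material, divided by one constant.

| flask | solid substrate | reagent | remark | time |
|---|---|---|---|---|
| larch | 0.54 M | 1.05 equiv | run made earlier |  |
| elm | 1.2 M | 1.05 equiv | run made earlier |  |
| ash | 0.80 M | 1.6 equiv | run made earlier |  |
| flask | 0.80 M | 1.05 equiv |  | 1.0 h |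

| run | time / min | starting material / % | triple product / % | mono adduct / % | isomer of the product / % | bis adduct / % | solid substrate / % |
|---|---|---|---|---|---|---|---|
| larch | 6.00 | 31 | 0 | 12 | 2 | 0 | 60 |
| larch | 15.0 | 44 | 0 | 29 | 0 | 1 | 24 |
| larch | 20.0 | 50 | 6 | 36 | 1 | 3 | 11 |
| larch | 30.0 | 39 | 2 | 51 | 1 | 7 | 0 |
| larch | 40.0 | 30 | 3 | 60 | 5 | 5 | 2 |
| larch | 50.0 | 28 | 4 | 63 | 3 | 6 | 0 |
| elm | 4.00 | 11 | 1 | 6 | 1 | 0 | 88 |
| elm | 6.00 | 11 | 0 | 10 | 0 | 4 | 83 |
| elm | 8.00 | 18 | 0 | 12 | 1 | 1 | 71 |
| elm | 15.0 | 18 | 2 | 24 | 4 | 2 | 59 |
| elm | 20.0 | 18 | 2 | 28 | 0 | 7 | 48 |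
| elm | 30.0 | 18 | 7 | 36 | 3 | 7 | 33 |
| elm | 50.0 | 22 | 9 | 49 | 3 | 8 | 9 |
| ash | 4.00 | 18 | 6 | 6 | 2 | 1 | 75 |
| ash | 8.00 | 19 | 0 | 19 | 0 | 0 | 64 |
| ash | 15.0 | 21 | 1 | 35 | 2 | 4 | 39 |
| ash | 25.0 | 28 | 8 | 47 | 2 | 4 | 9 |
| ash | 50.0 | 8 | 21 | 58 | 4 | 5 | 0 |

(standard deviation of a reading: 2 percentage points)

- solid substrate is a solid; its amount is given per volume of the solution
- candidate steps: bis adduct <-> isomer of the product; reagent + mono adduct -> bis adduct; starting material + reagent -> mono adduct; solid substrate <-> starting material; reagent + bis adduct -> triple product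
- at the start none of the solid substrate is in solution
- starting material means what is dissolved; the solid is not counted in it

- the species in which most of what was charged as solid substrate, at 1.0 h sits (triple product / isomer of the product / mono adduct / bis adduct / starting material)
- the largest share itself, whichever of these holds it, in percent of the solid substrate charged

By 50.0 min in the larch run, 76.0% of the charge had taken reagent and 13.0% had gone past mono adduct. The ratio of mono adduct to starting material climbed from nothing through 0.720 at 20.0 min to 2.25. Counting the middle reading twice gave a mean of 0.922, so I read 5.39, the selectivity factor: how many times more readily starting material takes reagent than mono adduct does.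

For the flask I assumed the solid gone by the hour and took closing starting material as 25.0%, the mean of the last larch and elm readings. Had the whole charge dissolved at once, mono adduct would reach 64.2%. With starting material held at that fraction throughout, it would reach 57.5%. In the larch run starting material stood at 50% at 20.0 min, above my closing fraction, before falling to 28%, so I placed the flask between the two reckonings, at 60.9%.

The forecast said mono adduct at 60%, range 54% to 65%, in its words “mono adduct near 60%”.

The flask gave mono adduct at 59.0%, with starting material at 25.4%.

    bis adduct ⇌ isomer of the product (K = 0.668, k = 0.0206 s⁻¹)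
    reagent + mono adduct → bis adduct (k = 4.49 × 10⁻⁴ M⁻¹ s⁻¹)
    starting material + reagent → mono adduct (k = 0.00237 M⁻¹ s⁻¹)
    solid substrate ⇌ starting material, rate k4*(cs4 - [starting material]) while solid is left; crystals form when [starting material] > cs4 (solubility = 0.330 M, k = 0.00276 s⁻¹)
    reagent + bis adduct → triple product (k = 0.00302 M⁻¹ s⁻¹)

Carried to the flask's closing fractions, my factor made mono adduct 2.32 times faster than it was used. The neighbour charged with 0.260 equiv of reagent still held solid at 36.9%, with starting material at 40.5%. The held-fraction reckoning, fed that fraction and the reagent it spent, gave 22.8%. That neighbour's mono adduct stood at 21.3%, less than its starting material.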